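## Structural features

The target is a single cyclohexane ring (C1–C6) in which the quaternary C1 carries a hydroxyl and the carboxyl carbon C7, C2 and C6 are methylenes, and C3, C4 and C5 are three contiguous carbinol carbons. O3 is esterified with (E)-caffeic acid and O4 with (E)-p-coumaric acid, while O5–H, O1–H and the acid are free. O3 and O4 are cis, O4 and O5 trans, O1 is cis to O3 and C7 is cis to O5; C1 is stereogenic only because the two ring arms (C2–C3 and C6–C5) differ. The fragile parts are the two cinnamoyl esters on a cis-diol next to a free hydroxyl (migration and hydrolysis in base), the oxidizable catechol, the conjugated alkenes (no late hydrogenation) and the tertiary α-hydroxy acid. The real difficulty is to place two different acyl groups on adjacent secondary oxygens while a third stays free, and to fix the remote quaternary C1 relative to C3–C5. The key step uses the fact that C5 is a carbinol flanked by the C6 methylene, and that C6 is allylic once C1–C7 is written as an exocyclic alkene. The C5–C6 bond is then the bond made when an allylsilane adds to an aldehyde, and the chain C1–C5 with cis oxygens on C3 and C4 is a 2-deoxypentose of the L series.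

## Logic of the disconnections

**24 ⇒ 23.** The C7–O5 ester bond is re-formed and the three phenols are capped. Tying O5 to C7 hides both groups that must end free and flips the ring, so that O3 becomes equatorial and O4 axial. The forward unveiling must be acidic, because base would move the acyl groups among O3, O4 and O5.

**23 ⇒ 19 + 21 (used as 22).** The O4–acyl bond is cut. The axial O4 is the less reactive oxygen and is acylated second with an activated donor. The forward step must not move the O3 ester or touch the tertiary O1. 21 comes from 20 by O-acetylation.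

**19 ⇒ 15 + 17 (used as 18).** The O3–acyl bond is cut. In 15 the equatorial O3–H is the most accessible of three hydroxyls, so the gain is a triol that needs no protecting group. The demand is regioselectivity. 17 comes from 16.

**15 ⇒ 14 ⇒ 13.** The lactone C7–O5 bond and the O5–benzyl bond are cut. The benzyl group is needed earlier (next paragraph) and must leave by hydrogenolysis before any cinnamate is present.

**13 ⇒ 12 ⇒ 11 ⇒ 10.** C7 is taken back from acid to primary alcohol, the C7–O bond is cut (epoxide opening), then the C1–O bond (epoxide to alkene). C1 becomes trigonal, so the quaternary stereocenter disappears and can be rebuilt under the direction of the axial O3–H. This demands a free O3–H, and an O5 mask that cannot direct, survives hydroxide and does not migrate.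

**10 ⇒ 9 ⇒ 8.** Protecting groups are exchanged: acetonide back on O3/O4, benzyl off O5. In 8 only O5–H is free, so O5 is distinguished from O3 and O4 without any selectivity problem.

**8 ⇒ 7.** The C5–C6 bond is cut. This opens the carbocycle to an acyclic aldehyde whose only stereocenters, C3 and C4, sit in a cis-acetonide. The forward step must set C5 trans to O4 under non-basic conditions.

**7 ⇒ 6 ⇒ 3 + 4 (via 5).** The aldehyde is taken back to the primary alcohol, and the C1–C6 and C1–C7 bonds are cut. Both silylmethyl carbons come from 4, two equivalents of which add to the one acyl carbon of 3; the ring oxygen of 3 becomes the C5 hydroxyl without a protecting group. Double addition must outrun enolization and β-elimination of O3.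

**3 ⇒ 2 ⇒ 1.** The lactone is taken back to the lactol and the acetonide removed. 1 holds C1–C5 with C3 and C4 in the required absolute configuration. The demand is acetonation at the cis-3,4-diol of the pyranose.

## Other disconnections considered

Alternative 1: The cut is the C1–O bond of the tertiary carbinol, together with a C2–O bond that exists only temporarily. It leads back to (−)-shikimic acid (A1), used as its methyl ester 5-silyl ether (A2).
- Forward key step: a peracid, held by hydrogen bonds to the allylic O3–H and to O4–H, would epoxidize C1=C2 of A2 to the epoxide A3, with the new C1–O bond cis to O3. C2–O would then be removed by opening at C2 with halide and reductive dehalogenation; desilylation and lactonization would reach 15.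
- In its favour: all seven carbons and the centers C3–C5 are present in A1, and no C–C bond has to be made. The oxygen at C1 is delivered by an allylic hydroxyl, a stronger directing arrangement than the homoallylic one of step 8. On these points it is the better plan.
- Against it: the alkene is conjugated to the ester and is a poor partner for an electrophilic peracid. The usual reductive openings of α,β-epoxy esters break the α C–O bond, which is the one to keep, so the C2–O bond would first have to be exchanged for a C2–halogen bond. The 2,3-epoxy alcohol unit of A3 can rearrange in base. A2 requires selective silylation of O5 beside O3–H and O4–H.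
- Comparison: in structure the alternative starts far closer to the target. In mechanism its key step is an electronically mismatched oxygen transfer, while the chosen key step forms a ring and a stereocenter at once, so neither is clearly safer. In step economy the alternative should need about half the steps to reach 15 and is the better one.

Alternative 2: The cut is the C4=C5 bond of the cyclohexene A5, opened to the acyclic diene A4, in which C1 and C3 are already in place.
- Forward key step: ring-closing metathesis of A4 with the second-generation Grubbs catalyst. Hydroxyl-directed oxygen transfer to C4=C5 from the O3 face, then attack of the C7 carboxyl at C5 with inversion, would give 15 directly.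
- In its favour: the ring closure creates no stereocenter and is as reliable as any six-membered closure. The relay sets C4 and C5 stereospecifically (syn oxygen transfer, anti opening) and delivers O5 already in the lactone, so no O5 protecting group is needed. Here the alternative is the better.
- Against it: the two stereocenters of A4 are 1,3-related across a methylene and one is quaternary. They have no obvious chiral-pool source and must be made by asymmetric synthesis, with induction to a tetrasubstituted carbon that is not reliably high. The allylic alcohol may also isomerize to a ketone if the catalyst decomposes.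
- Comparison: the chosen plan takes C3 and C4 from the sugar and sets C5 and C1 by substrate control in a ring. The alternative must create C1 and C3 in an open chain and then relays C4 and C5. Its ring closure is more predictable than step 5, but its stereochemical burden moves to the acyclic stage. In steps it should be equal or slightly shorter to 15.

Alternative 3: The cut goes through C1–C6 and C2–C3, a retro-Diels–Alder reaction to buta-1,3-diene (A7) and the chiral methylene dioxolanone A6. For the natural series the acetal carbon of A6 has to be R.
- Forward key step: thermal cycloaddition on the face of A6 away from the tert-butyl group, giving the spiro adduct A8 with C1 set. Acetal cleavage, halolactonization onto C5, elimination to the C3=C4 alkene and cis-dihydroxylation away from the lactone bridge would give 15.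
- In its favour: two C–C bonds and the ring form in one step from simple components. C1 is fixed first and C5, C3 and C4 are relayed from it within a rigid bicyclic framework. O5 needs no protecting group. It is probably the shortest way to 15; on stereochemical relay and step count it is the better plan.
- Against it: the absolute configuration of the whole molecule rests on one facial selection by a remote tert-butyl group. A7 is unactivated, so heat and pressure are needed and polymerization of A6 competes. A6 takes several steps and needs the less common enantiomer of its chiral-pool source.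
- Comparison: in the chosen plan C3 and C4 are enantiopure by origin and no auxiliary is needed, which is its structural merit. A thermal cycloaddition and a halolactonization are at least as dependable as the Lewis-acid cyclization and directed epoxidation used here. In step economy the alternative is better.

Key step: step 5

Remarks on the chemistry (assumptions):
- Quinic acid numbering is used throughout (C1 quaternary, C7 carboxyl carbon). The target is read as the 3-O-caffeoyl-4-O-p-coumaroyl ester of (−)-quinic acid.
- Atom-by-atom comparison of the configurations confirms that ring C3 and C4 of the target correspond to C3 (R) and C4 (S) of 2-deoxy-L-ribose, and that 7 and 8 carry them unchanged. Compound 1 is drawn open-chain for atom bookkeeping although it is a hemiacetal.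
- The open-chain Felkin rotamer cannot be used to predict C5 in step 5, because it would lead to the 4,5-cis isomer. The argument for trans is made in the step.
- O5 is carried as a benzyl ether and not as a silyl ether, because it must survive hot hydroxide in step 9 without migrating to O4.

## Route

Step 1
Reactants: 1 2-deoxy-L-ribose
Product: 2 3,4-O-isopropylidene-2-deoxy-L-erythro-pentopyranose (lactol; anomeric mixture)
Conditions: 2-methoxypropene, PPTS (cat.), EtOAc, 0 °C → rt
Reagents that add atoms: 2-methoxypropene, COC(C)=C
Why: Kinetic acetonation of the pyranose engages its only cis-vicinal diol (O3/O4) as a dioxolane and leaves the anomeric hydroxyl free; acetal formation under mild acid, no stereocenter touched.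

Step 2
Reactants: 2 3,4-O-isopropylidene-2-deoxy-L-erythro-pentopyranose
Product: 3 3,4-O-isopropylidene-2-deoxy-L-erythro-pentono-1,5-lactone
Conditions: PhI(OAc)2, TEMPO (cat.), CH2Cl2, rt
Reagents that add atoms: none
Why: Oxoammonium-mediated oxidation of a lactol to the lactone; the near-neutral medium leaves the acetonide and both stereocenters alone.

Step 3
Reactants: 3 3,4-O-isopropylidene-2-deoxy-L-erythro-pentono-1,5-lactone; 4 (trimethylsilyl)methylmagnesium chloride (two equivalents enter the product)
Product: 6 [(4S,5R)-2,2-dimethyl-5-{2-[(trimethylsilyl)methyl]prop-2-en-1-yl}-1,3-dioxolan-4-yl]methanol, via bis(silylmethyl) carbinol 5 (not isolated)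
Conditions: Me3SiCH2MgCl (5 equiv), CeCl3 (5 equiv), THF, −78 °C → rt; aq. NH4Cl; then SiO2, CH2Cl2, rt
Reagents that add atoms: (trimethylsilyl)methylmagnesium chloride (second equivalent of 4), C[Si](C)(C)C[Mg]Cl
Why: The weakly basic organocerium reagent Me3SiCH2CeCl2, formed from 4 and CeCl3, adds twice to the lactone carbonyl, so that two silylmethyl groups from two equivalents of 4 sit on C1 of 5 while enolization and β-elimination of O3 are suppressed; the tertiary β,β'-disilyl carbinol then loses Me3SiOH on silica (Peterson elimination) to leave the 2-substituted allylsilane, and the former ring oxygen is released as the C5 primary alcohol.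

Step 4
Reactants: 6 [(4S,5R)-2,2-dimethyl-5-{2-[(trimethylsilyl)methyl]prop-2-en-1-yl}-1,3-dioxolan-4-yl]methanol
Product: 7 (4R,5R)-2,2-dimethyl-5-{2-[(trimethylsilyl)methyl]prop-2-en-1-yl}-1,3-dioxolane-4-carbaldehyde (cis-dioxolane)
Conditions: Dess–Martin periodinane, NaHCO3, CH2Cl2, 0 °C → rt; used at once
Reagents that add atoms: none
Why: Buffered Dess–Martin oxidation stops at the aldehyde and avoids both acid (protodesilylation) and amine base (C4 epimerization, β-elimination of O3).

Step 5
Reactants: 7 (4R,5R)-2,2-dimethyl-5-{2-[(trimethylsilyl)methyl]prop-2-en-1-yl}-1,3-dioxolane-4-carbaldehyde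
Product: 8 (3aS,4R,7aR)-2,2-dimethyl-6-methylidenehexahydro-1,3-benzodioxol-4-ol (ring numbering of the target: 3,4-O-isopropylidene, 5-OH trans to O4, C1=C7 exocyclic)
Conditions: BF3·OEt2 (1.1 equiv), CH2Cl2, −78 °C; aq. NaHCO3
Reagents that add atoms: none
Why: BF3 binds the aldehyde oxygen and the terminal alkene carbon of the allylsilane (the future C6) attacks C5 in an SE2' sense; the cation developing at C1 is stabilized by the β C–Si bond and collapses by loss of Me3SiF to the exocyclic C1=C7 alkene. The closest known reaction type is the intramolecular Hosomi–Sakurai cyclization of 2-(silylmethyl)allyl-tethered aldehydes to 3-methylenecyclohexanols. The ring closes 6-exo-trig at the carbonyl (O5 stays outside the ring) with the allyl π bond inside the new ring, through an open chair-like transition state. The new stereocenter C5 is controlled by C4: in the favoured chair the C4–O bond is antiperiplanar to the forming C5–C6 bond (Anh-type σ* stabilization), which puts O4 equatorial and O3 axial in the cis-fused dioxolane, and the BF3-bound carbonyl oxygen takes the equatorial site to avoid a syn-axial contact with O3, so O5 should end trans to O4. Because the nucleophile is tethered through C3, this is the rotamer opposite to the open-chain Felkin one; the flipped chair with O4 and O5 both axial and their dipoles opposed (Cornforth-like) leads to the same trans product. The step needs diastereoselectivity at C5 only, since the silylmethyl group fixes which allyl terminus reacts and where the alkene ends. No base is present and the temperature is low, so C4 epimerization and β-elimination of O3 in the α,β-dialkoxy aldehyde should not compete and the acetonide should survive.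

Step 6
Reactants: 8 (3aS,4R,7aR)-2,2-dimethyl-6-methylidenehexahydro-1,3-benzodioxol-4-ol
Product: 9 (3aS,4R,7aR)-4-(benzyloxy)-2,2-dimethyl-6-methylidenehexahydro-1,3-benzodioxole
Conditions: NaH, BnBr, Bu4NI (cat.), THF, 0 °C → rt
Reagents that add atoms: benzyl bromide, BrCc1ccccc1
Why: Williamson etherification of the only free hydroxyl; the benzyl ether survives aqueous acid, peroxide, hot hydroxide and the later oxidation, cannot migrate to O4, and leaves by hydrogenolysis before any cinnamate is present.

Step 7
Reactants: 9 (3aS,4R,7aR)-4-(benzyloxy)-2,2-dimethyl-6-methylidenehexahydro-1,3-benzodioxole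
Product: 10 (1R,2R,3R)-3-(benzyloxy)-5-methylidenecyclohexane-1,2-diol (target numbering: 3,4-diol, 5-OBn)
Conditions: AcOH–H2O (4:1), 45 °C
Reagents that add atoms: none
Why: Acid hydrolysis of the dioxolane under conditions too mild to isomerize the 1,1-disubstituted alkene or cleave the benzyl ether.

Step 8
Reactants: 10 (1R,2R,3R)-3-(benzyloxy)-5-methylidenecyclohexane-1,2-diol
Product: 11 (3S,5R,6R,7R)-5-(benzyloxy)-1-oxaspiro[2.5]octane-6,7-diol (epoxide oxygen on C1 cis to O3)
Conditions: VO(acac)2 (cat.), t-BuOOH (in decane), CH2Cl2, 0 °C → rt
Reagents that add atoms: tert-butyl hydroperoxide, CC(C)(C)OO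
Why: Hydroxyl-directed epoxidation: the t-BuOO–V species formed from VO(acac)2 and bound to the axial homoallylic O3 (O4 and O5 equatorial in the favoured chair) delivers oxygen to the top face of C1=C7, so the new C1–O bond is cis to O3; the etherified O5 cannot direct to the other face.

Step 9
Reactants: 11 (3S,5R,6R,7R)-5-(benzyloxy)-1-oxaspiro[2.5]octane-6,7-diol
Product: 12 (1S,3R,4R,5R)-5-(benzyloxy)-1-(hydroxymethyl)cyclohexane-1,3,4-triol
Conditions: KOH, DMSO–H2O, 90 °C
Reagents that add atoms: water, O
Why: Hydroxide opens the 2,2-disubstituted oxirane by SN2 attack at the unsubstituted C7, so the C1–O bond and the C1 configuration are untouched; acid is avoided because it would ionize the tertiary C1–O bond.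

Step 10
Reactants: 12 (1S,3R,4R,5R)-5-(benzyloxy)-1-(hydroxymethyl)cyclohexane-1,3,4-triol
Product: 13 5-O-benzyl-(−)-quinic acid [(1S,3R,4R,5R)-5-(benzyloxy)-1,3,4-trihydroxycyclohexane-1-carboxylic acid]
Conditions: TEMPO (cat.), NaOCl (cat.), NaClO2, MeCN–phosphate buffer (pH 6.7), 35 °C
Reagents that add atoms: sodium chlorite, [Na+].[O-]Cl=O
Why: The hindered oxoammonium salt oxidizes the primary C7 hydroxyl in preference to the secondary ones and chlorite takes the aldehyde on to the acid; the tertiary O1–H cannot be oxidized.

Step 11
Reactants: 13 5-O-benzyl-(−)-quinic acid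
Product: 15 1,5-quinide [(1S,3R,4R,5R)-1,3,4-trihydroxy-6-oxabicyclo[3.2.1]octan-7-one], via (−)-quinic acid 14 (not isolated)
Conditions: H2 (1 atm), Pd/C, MeOH, rt; filter, evaporate; then Amberlyst 15 (H+ form), toluene–DMF, reflux (Dean–Stark)
Reagents that add atoms: none
Why: Hydrogenolysis frees O5 while no alkene is present; acid-catalysed dehydration of the crude acid then closes the γ-lactone between C7 and O5, the only hydroxyl cis to the carboxyl and able to reach it, with a ring flip.

Step 12
Reactants: 16 caffeic acid
Product: 17 (E)-3-(3,4-diacetoxyphenyl)prop-2-enoic acid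
Conditions: Ac2O (3 equiv), pyridine, DMAP (cat.), 0 °C → rt; aqueous work-up
Reagents that add atoms: acetic anhydride, CC(=O)OC(C)=O
Why: Acetylation of both phenols masks the catechol against oxidation and self-acylation; the acetates later leave in the same acidic hydrolysis as the lactone.

Step 13
Reactants: 15 1,5-quinide; 17 (E)-3-(3,4-diacetoxyphenyl)prop-2-enoic acid
Product: 19 3-O-[(E)-3,4-diacetoxycinnamoyl]-1,5-quinide, via 3,4-diacetoxycinnamoyl chloride 18 (not isolated)
Conditions: 17, (COCl)2, DMF (cat.), CH2Cl2, 0 °C → rt, evaporate; then 15, pyridine, −20 → 0 °C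
Reagents that add atoms: none
Why: In the lactone O3–H is equatorial and open, O4–H is axial and O1–H is tertiary, so one equivalent of the acid chloride should acylate O3 by nucleophilic acyl substitution at low temperature.

Step 14
Reactants: 20 p-coumaric acid
Product: 21 (E)-3-(4-acetoxyphenyl)prop-2-enoic acid
Conditions: Ac2O, pyridine, DMAP (cat.), 0 °C → rt; aqueous work-up
Reagents that add atoms: acetic anhydride, CC(=O)OC(C)=O
Why: Phenol acetylation, as in step 12.

Step 15
Reactants: 19 3-O-[(E)-3,4-diacetoxycinnamoyl]-1,5-quinide; 21 (E)-3-(4-acetoxyphenyl)prop-2-enoic acid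
Product: 23 3-O-[(E)-3,4-diacetoxycinnamoyl]-4-O-[(E)-4-acetoxycinnamoyl]-1,5-quinide, via 4-acetoxycinnamoyl chloride 22 (not isolated)
Conditions: 21, (COCl)2, DMF (cat.), CH2Cl2, 0 °C → rt, evaporate; then 19, DMAP (cat.), pyridine–CH2Cl2, 0 °C → rt
Reagents that add atoms: none
Why: DMAP-catalysed acylation of the remaining secondary, axial O4–H; the tertiary O1–H next to the lactone carbonyl should react much more slowly, and the anhydrous weakly basic medium gives the O3 ester little chance to migrate.

Step 16
Reactants: 23 3-O-[(E)-3,4-diacetoxycinnamoyl]-4-O-[(E)-4-acetoxycinnamoyl]-1,5-quinide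
Product: 24 3-O-caffeoyl-4-O-p-coumaroyl-(−)-quinic acid (target)
Conditions: 1 M HCl (aq)–THF (1:3), rt
Reagents that add atoms: water, O
Why: Acid-catalysed hydrolysis opens the strained bicyclic γ-lactone (freeing O5–H and the acid) and cleaves the three aryl acetates, which are far more labile than the two conjugated secondary cinnamates; acidic pH suppresses acyl migration among O3, O4 and O5.

## Compound list

1 | 2-deoxy-L-ribose [(3R,4S)-3,4,5-trihydroxypentanal, drawn open-chain] | O=CC[C@@H](O)[C@@H](O)CO | starting material
2 | 3,4-O-isopropylidene-2-deoxy-L-erythro-pentopyranose (anomeric mixture) | OC1C[C@H]2OC(C)(C)O[C@H]2CO1 | intermediate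
3 | 3,4-O-isopropylidene-2-deoxy-L-erythro-pentono-1,5-lactone | O=C1C[C@H]2OC(C)(C)O[C@H]2CO1 | intermediate
4 | (trimethylsilyl)methylmagnesium chloride | C[Si](C)(C)C[Mg]Cl | starting material
5 | [(4S,5R)-5-{2-hydroxy-3-(trimethylsilyl)-2-[(trimethylsilyl)methyl]propyl}-2,2-dimethyl-1,3-dioxolan-4-yl]methanol (formed in the flask) | C[Si](C)(C)CC(O)(C[Si](C)(C)C)C[C@H]1OC(C)(C)O[C@H]1CO | intermediate
6 | [(4S,5R)-2,2-dimethyl-5-{2-[(trimethylsilyl)methyl]prop-2-en-1-yl}-1,3-dioxolan-4-yl]methanol | C[Si](C)(C)CC(=C)C[C@H]1OC(C)(C)O[C@H]1CO | intermediate
7 | (4R,5R)-2,2-dimethyl-5-{2-[(trimethylsilyl)methyl]prop-2-en-1-yl}-1,3-dioxolane-4-carbaldehyde | C[Si](C)(C)CC(=C)C[C@H]1OC(C)(C)O[C@H]1C=O | intermediate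
8 | (3aS,4R,7aR)-2,2-dimethyl-6-methylidenehexahydro-1,3-benzodioxol-4-ol | C=C1C[C@@H](O)[C@@H]2OC(C)(C)O[C@@H]2C1 | intermediate
9 | (3aS,4R,7aR)-4-(benzyloxy)-2,2-dimethyl-6-methylidenehexahydro-1,3-benzodioxole | C=C1C[C@@H](OCc3ccccc3)[C@@H]2OC(C)(C)O[C@@H]2C1 | intermediate
10 | (1R,2R,3R)-3-(benzyloxy)-5-methylidenecyclohexane-1,2-diol | C=C1C[C@@H](OCc2ccccc2)[C@H](O)[C@H](O)C1 | intermediate
11 | (3S,5R,6R,7R)-5-(benzyloxy)-1-oxaspiro[2.5]octane-6,7-diol | C1O[C@]12C[C@@H](O)[C@@H](O)[C@H](OCc3ccccc3)C2 | intermediate
12 | (1S,3R,4R,5R)-5-(benzyloxy)-1-(hydroxymethyl)cyclohexane-1,3,4-triol | OC[C@]1(O)C[C@@H](O)[C@@H](O)[C@H](OCc2ccccc2)C1 | intermediate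
13 | 5-O-benzyl-(−)-quinic acid | OC(=O)[C@]1(O)C[C@@H](O)[C@@H](O)[C@H](OCc2ccccc2)C1 | intermediate
14 | (−)-quinic acid (formed in the flask) | OC(=O)[C@]1(O)C[C@@H](O)[C@@H](O)[C@H](O)C1 | intermediate
15 | 1,5-quinide [(1S,3R,4R,5R)-1,3,4-trihydroxy-6-oxabicyclo[3.2.1]octan-7-one] | O=C1O[C@@H]2C[C@@]1(O)C[C@@H](O)[C@H]2O | intermediate
16 | caffeic acid | OC(=O)/C=C/c1ccc(O)c(O)c1 | starting material
17 | (E)-3-(3,4-diacetoxyphenyl)prop-2-enoic acid | OC(=O)/C=C/c1ccc(OC(C)=O)c(OC(C)=O)c1 | intermediate
18 | (E)-3-(3,4-diacetoxyphenyl)prop-2-enoyl chloride (formed in the flask) | ClC(=O)/C=C/c1ccc(OC(C)=O)c(OC(C)=O)c1 | intermediate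
19 | 3-O-[(E)-3,4-diacetoxycinnamoyl]-1,5-quinide | O=C1O[C@@H]2C[C@@]1(O)C[C@@H](OC(=O)/C=C/c3ccc(OC(C)=O)c(OC(C)=O)c3)[C@H]2O | intermediate
20 | p-coumaric acid | OC(=O)/C=C/c1ccc(O)cc1 | starting material
21 | (E)-3-(4-acetoxyphenyl)prop-2-enoic acid | OC(=O)/C=C/c1ccc(OC(C)=O)cc1 | intermediate
22 | (E)-3-(4-acetoxyphenyl)prop-2-enoyl chloride (formed in the flask) | ClC(=O)/C=C/c1ccc(OC(C)=O)cc1 | intermediate
23 | 3-O-[(E)-3,4-diacetoxycinnamoyl]-4-O-[(E)-4-acetoxycinnamoyl]-1,5-quinide | O=C1O[C@@H]2C[C@@]1(O)C[C@@H](OC(=O)/C=C/c3ccc(OC(C)=O)c(OC(C)=O)c3)[C@H]2OC(=O)/C=C/c4ccc(OC(C)=O)cc4 | intermediate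
24 | 3-O-caffeoyl-4-O-p-coumaroyl-(−)-quinic acid [(1R,3R,4S,5R)-3-{[(E)-3-(3,4-dihydroxyphenyl)prop-2-enoyl]oxy}-1,5-dihydroxy-4-{[(E)-3-(4-hydroxyphenyl)prop-2-enoyl]oxy}cyclohexane-1-carboxylic acid] | O=C(/C=C/c1ccc(O)cc1)O[C@H]1[C@H](O)C[C@](O)(C(=O)O)C[C@H]1OC(=O)/C=C/c1ccc(O)c(O)c1 | target

## Step count and least certain steps

Total step count: 16. Longest linear sequence: 14 (steps 1–11, 13, 15 and 16); steps 12 and 14 are one-step side branches.

**Step 5 (key step).** The most likely failure is poor facial selectivity at the aldehyde, because two chair arrangements of similar energy are open and BF3 cannot chelate. Epimerization at C4 or protodesilylation before ring closure are lesser risks. Fallback, setting out from 7 and returning at 8: the cyclization is run for conversion alone and the separated C5 epimer, (3aS,4S,7aR)-2,2-dimethyl-6-methylidenehexahydro-1,3-benzodioxol-4-ol F1, is inverted by a Mitsunobu reaction (4-nitrobenzoic acid, PPh3, DIAD, THF) to (3aR,4R,7aR)-2,2-dimethyl-6-methylidenehexahydro-1,3-benzodioxol-4-yl 4-nitrobenzoate F2. Methanolysis of F2 (K2CO3, MeOH) gives 8. Displacement occurs on the face away from the acetonide.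

**Step 8.** The most likely failure is insufficient face discrimination or slow oxygen transfer. Direction by a homoallylic hydroxyl to an exocyclic alkene is weaker than allylic direction and depends on the chair with axial O3, and the cis-diol may chelate vanadium and slow turnover. Fallback, setting out from 10 and returning at 11: the oxygen is delivered through a covalent tether. The dilithium alkoxide of 10 (n-BuLi, THF, −78 °C) is carboxylated with CO2 and treated with I2; the O3 carbonate closes onto C1 to give the iodo carbonate 7-(benzyloxy)-6-hydroxy-1-(iodomethyl)-2,4-dioxabicyclo[3.3.1]nonan-3-one F3, in which the C1–O bond is necessarily cis to O3. K2CO3 in MeOH then cleaves the carbonate and the C1 alkoxide displaces iodide to give 11.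

**Step 10.** The most likely failure is loss of chemoselectivity: oxidation at the secondary hydroxyls or cleavage of the C1–C7 bond at the α-hydroxy aldehyde stage. Fallback, setting out from 11 and returning at 13: the cis-diol is masked first (2-methoxypropene, PPTS) as the 3,4-O-isopropylidene derivative of 11 F4. The epoxide is opened as in step 9 to the 3,4-O-isopropylidene derivative of 12 F5. The now single oxidizable hydroxyl is oxidized as in step 10 to 5-O-benzyl-3,4-O-isopropylidenequinic acid F6. Aqueous acetic acid then removes the acetonide to give 13.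

**Step 13.** The most likely failure is incomplete regioselectivity between O3 and O4, with some bis-acylation, since it rests only on the equatorial/axial difference. Fallback, setting out from 15 and returning at 23 (steps 13 and 15 are both replaced): O3 is blocked with the bulkier, more discriminating silyl chloride (TBSCl, imidazole, DMF) as 3-O-(tert-butyldimethylsilyl)-1,5-quinide F7. O4 is acylated with 22 (DMAP, pyridine) to 3-O-(tert-butyldimethylsilyl)-4-O-[(E)-4-acetoxycinnamoyl]-1,5-quinide F8. The silyl group is removed under acidic fluoride conditions (HF·pyridine, THF) to 4-O-[(E)-4-acetoxycinnamoyl]-1,5-quinide F9. O3 is then acylated with 18 to give 23.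

**Step 16.** The most likely failure is slow, incomplete hydrolysis, with partial cleavage of the cinnamoyl esters during the long exposure needed for three aryl acetates and the lactone together. Fallback, setting out from 23 and returning at 24: the two events are separated and the aryl acetates are removed by a different, near-neutral process (NH4OAc, aqueous THF, no alcohol so that the lactone is not transesterified). This gives 3-O-caffeoyl-4-O-p-coumaroyl-1,5-quinide F10. The lactone of F10 alone is then opened by a short hydrolysis in dilute aqueous acid, stopped as soon as ester loss begins.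

## Further compounds

F1 | step 5 | (3aS,4S,7aR)-2,2-dimethyl-6-methylidenehexahydro-1,3-benzodioxol-4-ol | C=C1C[C@H](O)[C@@H]2OC(C)(C)O[C@@H]2C1
F2 | step 5 | (3aR,4R,7aR)-2,2-dimethyl-6-methylidenehexahydro-1,3-benzodioxol-4-yl 4-nitrobenzoate | C=C1C[C@@H](OC(=O)c3ccc(cc3)[N+](=O)[O-])[C@@H]2OC(C)(C)O[C@@H]2C1
F3 | step 8 | 7-(benzyloxy)-6-hydroxy-1-(iodomethyl)-2,4-dioxabicyclo[3.3.1]nonan-3-one (carbonate bridge from O3 to C1, ring configuration of 10) | IC[C@@]12C[C@@H](OCc3ccccc3)[C@H](O)[C@@H](C1)OC(=O)O2
F4 | step 10 | 3,4-O-isopropylidene derivative of 11 | C1O[C@]12C[C@H]3OC(C)(C)O[C@H]3[C@H](OCc4ccccc4)C2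
F5 | step 10 | 3,4-O-isopropylidene derivative of 12 | OC[C@]1(O)C[C@H]2OC(C)(C)O[C@H]2[C@H](OCc3ccccc3)C1
F6 | step 10 | 5-O-benzyl-3,4-O-isopropylidenequinic acid | OC(=O)[C@]1(O)C[C@H]2OC(C)(C)O[C@H]2[C@H](OCc3ccccc3)C1
F7 | step 13 | 3-O-(tert-butyldimethylsilyl)-1,5-quinide | O=C1O[C@@H]2C[C@@]1(O)C[C@@H](O[Si](C)(C)C(C)(C)C)[C@H]2O
F8 | step 13 | 3-O-(tert-butyldimethylsilyl)-4-O-[(E)-4-acetoxycinnamoyl]-1,5-quinide | O=C1O[C@@H]2C[C@@]1(O)C[C@@H](O[Si](C)(C)C(C)(C)C)[C@H]2OC(=O)/C=C/c3ccc(OC(C)=O)cc3
F9 | step 13 | 4-O-[(E)-4-acetoxycinnamoyl]-1,5-quinide | O=C1O[C@@H]2C[C@@]1(O)C[C@@H](O)[C@H]2OC(=O)/C=C/c3ccc(OC(C)=O)cc3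
F10 | step 16 | 3-O-caffeoyl-4-O-p-coumaroyl-1,5-quinide | O=C1O[C@@H]2C[C@@]1(O)C[C@@H](OC(=O)/C=C/c3ccc(O)c(O)c3)[C@H]2OC(=O)/C=C/c4ccc(O)cc4
A1 | alternative 1 | (−)-shikimic acid [(3R,4S,5R)-3,4,5-trihydroxycyclohex-1-ene-1-carboxylic acid] | OC(=O)C1=C[C@@H](O)[C@@H](O)[C@H](O)C1
A2 | alternative 1 | methyl 5-O-(tert-butyldimethylsilyl)shikimate | COC(=O)C1=C[C@@H](O)[C@@H](O)[C@H](O[Si](C)(C)C(C)(C)C)C1
A3 | alternative 1 | methyl 1,2-epoxy-5-O-(tert-butyldimethylsilyl)shikimate (epoxide cis to O3) | COC(=O)[C@@]12C[C@@H](O[Si](C)(C)C(C)(C)C)[C@H](O)[C@H](O)[C@@H]1O2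
A4 | alternative 2 | ethyl (2R,4R)-2,4-dihydroxy-2-(prop-2-en-1-yl)hex-5-enoate | CCOC(=O)[C@@](O)(CC=C)C[C@@H](O)C=C
A5 | alternative 2 | ethyl (1R,3R)-1,3-dihydroxycyclohex-4-ene-1-carboxylate (1,3-cis) | CCOC(=O)[C@]1(O)C[C@@H](O)C=CC1
A6 | alternative 3 | (2R)-2-tert-butyl-5-methylidene-1,3-dioxolan-4-one | O=C1O[C@H](C(C)(C)C)OC1=C
A7 | alternative 3 | buta-1,3-diene | C=CC=C
A8 | alternative 3 | (2R,5S)-2-tert-butyl-1,3-dioxaspiro[4.5]dec-7-en-4-one | O=C1O[C@H](C(C)(C)C)O[C@@]12CC=CCC2
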